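## Retrosynthetic overview

- Cut the C(=O)–CH2 bond. The ketone carbon becomes an aryl acyl anion (the 2‑lithio‑1,3‑dithiane of the salicylaldehyde half). It opens the CH2 terminus of an enantiopure aryl oxirane. Dithiane hydrolysis is the last operation.
- Left half: the oxirane comes from asymmetric transfer hydrogenation of an α‑chloroketone. The chroman ring is made first, from 4‑hydroxyphenacyl chloride and isoprene.
- Right half: the dihydrobenzofuran ring is made first, by an enantioselective Pd annulation of 5‑bromo‑2,4‑dihydroxybenzaldehyde with isoprene. Markovnikov hydration of the isopropenyl group follows.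
- Each heterocycle is closed in the first step of its branch. No ring is formed after the union, and no protecting group is used.

Assumption: compounds 1, 2 and 6 are bought as catalogue chemicals.

## Route

Step 1
Reactants: 1 2-chloro-1-(4-hydroxyphenyl)ethan-1-one; 2 isoprene
Product: 3 2-chloro-1-(2,2-dimethylchroman-6-yl)ethan-1-one
Conditions: 85% H3PO4, xylene, 30–35 °C, 20 h (2 added slowly, 1.5 equiv)
Reagents that add atoms: none
Why: Acid-catalysed Friedel–Crafts prenylation ortho to the phenol (a position meta to the acyl group, so still nucleophilic) and then Markovnikov hydroalkoxylation of the prenyl alkene close the 2,2-dimethylchroman in one pot, a known isoprene chromanylation of 4-acylphenols that an α-chloroketone tolerates.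

Step 2
Reactants: 3 2-chloro-1-(2,2-dimethylchroman-6-yl)ethan-1-one
Product: 5 (R)-2,2-dimethyl-6-(oxiran-2-yl)chromane, via (R)-chlorohydrin 4 (not isolated)
Conditions: Cp*RhCl[(S,S)-TsDPEN] (0.2 mol %), HCO2H/Et3N 5:2, THF, rt; then 2 M aq NaOH, 0 °C to rt
Reagents that add atoms: none
Why: In this Noyori–Ikariya asymmetric transfer hydrogenation the (S,S)-TsDPEN catalyst gives the (R)-chlorohydrin (usually ≥95% ee for 2-chloroacetophenones), and hydroxide then closes the epoxide by intramolecular SN2 at CH2Cl without touching the stereocentre.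

Step 3
Reactants: 6 5-bromo-2,4-dihydroxybenzaldehyde; 2 isoprene
Product: 7 (S)-6-hydroxy-2-(prop-1-en-2-yl)-2,3-dihydrobenzofuran-5-carbaldehyde
Conditions: Pd2(dba)3·CHCl3 (2.5 mol %), TY-Phos (antipode of the ligand that gives (R)-tremetone, 6 mol %), K2CO3 (3 equiv), 2 (3 equiv), 1,4-dioxane, 80 °C, sealed tube
Reagents that add atoms: none
Why: In this enantioselective Larock-type heteroannulation (Heck/Tsuji–Trost cascade), oxidative addition into C–Br, carbopalladation of the unsubstituted vinyl terminus of isoprene and ligand-controlled attack of the neighbouring phenoxide on the π-allyl-Pd set C2 as S, the same reaction that turns 3-bromo-4-hydroxyacetophenone into tremetone.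

Step 4
Reactants: 7 (S)-6-hydroxy-2-(prop-1-en-2-yl)-2,3-dihydrobenzofuran-5-carbaldehyde
Product: 8 (S)-6-hydroxy-2-(2-hydroxypropan-2-yl)-2,3-dihydrobenzofuran-5-carbaldehyde
Conditions: Co(acac)2 (10 mol %), PhSiH3 (2 equiv), O2 (1 atm), THF, rt
Reagents that add atoms: dioxygen O=O
Why: Mukaiyama hydration (Co–H hydrogen-atom transfer to the 1,1-disubstituted alkene, O2 capture of the tertiary radical faster than β-aryloxy scission, silane reduction of the peroxide) gives the Markovnikov tertiary alcohol under neutral conditions that spare the chelated aldehyde, the phenol and the adjacent stereocentre.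

Step 5
Reactants: 8 (S)-6-hydroxy-2-(2-hydroxypropan-2-yl)-2,3-dihydrobenzofuran-5-carbaldehyde
Product: 9 (S)-5-(1,3-dithian-2-yl)-2-(2-hydroxypropan-2-yl)-2,3-dihydrobenzofuran-6-ol
Conditions: HS(CH2)3SH (1.1 equiv), Sc(OTf)3 (2 mol %), CH2Cl2, 0 °C to rt
Reagents that add atoms: propane-1,3-dithiol SCCCS
Why: Lewis-acid-catalysed dithioacetalisation converts the aldehyde into the Corey–Seebach acyl-anion precursor, and the mild triflate catalyst does not ionise the tertiary alcohol, whose cation would be destabilised by the β-aryloxy group.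

Step 6
Reactants: 9 (S)-5-(1,3-dithian-2-yl)-2-(2-hydroxypropan-2-yl)-2,3-dihydrobenzofuran-6-ol; 5 (R)-2,2-dimethyl-6-(oxiran-2-yl)chromane
Product: 11 (S)-1-(2,2-dimethylchroman-6-yl)-2-{2-[(S)-6-hydroxy-2-(2-hydroxypropan-2-yl)-2,3-dihydrobenzofuran-5-yl]-1,3-dithian-2-yl}ethan-1-ol, via trilithio dithiane 10 (not isolated)
Conditions: n-BuLi (3.3 equiv), THF/DMPU 6:1, −78 to −20 °C, 1.5 h; 5 (1.1 equiv), −78 to 0 °C; sat. aq NH4Cl
Reagents that add atoms: none
Why: In this Corey–Seebach umpolung on the unprotected trianion, the former aldehyde carbon, now a bulky 2-lithiodithiane carbanion, opens the epoxide by SN2 at the unhindered CH2, joining two intrinsically electrophilic carbons without breaking the benzylic C–O bond (R epoxide becomes S carbinol only through the CIP priority change), while the two OLi groups act as their own protection where an ortho silyl ether would suffer retro-Brook migration.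

Step 7
Reactants: 11 (S)-1-(2,2-dimethylchroman-6-yl)-2-{2-[(S)-6-hydroxy-2-(2-hydroxypropan-2-yl)-2,3-dihydrobenzofuran-5-yl]-1,3-dithian-2-yl}ethan-1-ol
Product: 12 (S)-3-(2,2-dimethylchroman-6-yl)-3-hydroxy-1-[(S)-6-hydroxy-2-(2-hydroxypropan-2-yl)-2,3-dihydrobenzofuran-5-yl]propan-1-one (target)
Conditions: MeI (10 equiv), CaCO3 (5 equiv), MeCN/H2O 9:1, 45 °C
Reagents that add atoms: water O
Why: In this alkylative dithiane hydrolysis, S-methylation makes sulfur a leaving group and water traps the aryl-stabilised thionium ion, while CaCO3 keeps the medium neutral so the β-hydroxy ketone neither dehydrates nor undergoes retro-aldol cleavage and both stereocentres persist.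

## Compound list

1 | 2-chloro-1-(4-hydroxyphenyl)ethan-1-one | O=C(CCl)c1ccc(O)cc1 | starting material
2 | isoprene (2-methylbuta-1,3-diene) | C=CC(C)=C | starting material
3 | 2-chloro-1-(2,2-dimethylchroman-6-yl)ethan-1-one | CC1(C)CCc2cc(C(=O)CCl)ccc2O1 | intermediate
4 | (R)-2-chloro-1-(2,2-dimethylchroman-6-yl)ethan-1-ol | CC1(C)CCc2cc([C@@H](O)CCl)ccc2O1 | intermediate
5 | (R)-2,2-dimethyl-6-(oxiran-2-yl)chromane | CC1(C)CCc2cc([C@@H]3CO3)ccc2O1 | intermediate
6 | 5-bromo-2,4-dihydroxybenzaldehyde | O=Cc1cc(Br)c(O)cc1O | starting material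
7 | (S)-6-hydroxy-2-(prop-1-en-2-yl)-2,3-dihydrobenzofuran-5-carbaldehyde | O=Cc1cc2c(cc1O)O[C@H](C(C)=C)C2 | intermediate
8 | (S)-6-hydroxy-2-(2-hydroxypropan-2-yl)-2,3-dihydrobenzofuran-5-carbaldehyde | O=Cc1cc2c(cc1O)O[C@H](C(C)(C)O)C2 | intermediate
9 | (S)-5-(1,3-dithian-2-yl)-2-(2-hydroxypropan-2-yl)-2,3-dihydrobenzofuran-6-ol | C1CSC(SC1)c1cc2c(cc1O)O[C@H](C(C)(C)O)C2 | intermediate
10 | trilithio derivative of 9 (2-lithiodithiane, lithium phenoxide, lithium tert-alkoxide) | [Li]C1(SCCCS1)c1cc2c(cc1O[Li])O[C@H](C(C)(C)O[Li])C2 | intermediate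
11 | (S)-1-(2,2-dimethylchroman-6-yl)-2-{2-[(S)-6-hydroxy-2-(2-hydroxypropan-2-yl)-2,3-dihydrobenzofuran-5-yl]-1,3-dithian-2-yl}ethan-1-ol | CC1(C)CCc2cc([C@@H](O)CC5(SCCCS5)c3cc4c(cc3O)O[C@H](C(C)(C)O)C4)ccc2O1 | intermediate
12 | (S)-3-(2,2-dimethylchroman-6-yl)-3-hydroxy-1-[(S)-6-hydroxy-2-(2-hydroxypropan-2-yl)-2,3-dihydrobenzofuran-5-yl]propan-1-one | CC1(C)CCc2cc([C@@H](O)CC(=O)c3cc4c(cc3O)O[C@H](C(C)(C)O)C4)ccc2O1 | target

## Step count and risks

Total step count: 7. Longest linear sequence: 5 (steps 3, 4, 5, 6, 7). The left branch needs steps 1 and 2 before it joins at step 6.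

The three steps most likely to fail:

**Step 6.** The third lithiation has to occur next to a phenoxide. The aggregated trianion may be too sluggish, or the electron-rich styrene oxide may open at the benzylic carbon or isomerise.

The fallback sets out from 9 and gives up the unprotected polyanion. The phenol alone is masked with ethyl vinyl ether/PPTS as the 1-ethoxyethyl ether of the dithiane F1. An acetal cannot migrate to carbon as a silyl group would. F1 is converted with 2.2 equiv n-BuLi into the alkoxide/carbanion dianion, which opens 5 to the coupled ethoxyethyl-protected hydroxy dithiane F2. PPTS in MeOH at rt removes the acetal, and the sequence comes back to the route at 11.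

**Step 3.** The substrate carries an extra free phenol and an aldehyde, and both regioselectivity on isoprene and ee depend on the ligand.

The fallback sets out from 6 and builds the ring by epoxide opening instead of π-allyl chemistry.
- Stille coupling with tributyl(3-methylbut-2-en-1-yl)stannane (Pd(PPh3)4, LiCl, DMF) gives 2,4-dihydroxy-5-prenylbenzaldehyde F3.
- Ac2O/pyridine gives the diacetate F4.
- Shi epoxidation with the D-fructose-derived ketone and Oxone gives the (R)-epoxide diacetate F5.
- K2CO3/MeOH removes the acetates, and the 4-phenoxide closes the ring 5-exo-tet with inversion at the secondary carbon.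

This comes back to the route directly at 8, so 7 and step 4 are skipped.

**Step 1.** The 4-acylphenol is a poor Friedel–Crafts partner, so the yield may be low and isoprene may oligomerise.

The fallback sets out from 2 and reverses the order of events. Phenol and 2 (Amberlyst-15 or H3PO4) give 2,2-dimethylchromane F6. Friedel–Crafts acylation of F6 with chloroacetyl chloride/AlCl3 (CH2Cl2, −10 °C) occurs para to the ring oxygen and comes back to the route at 3.

## Further compounds

F1 | step 6 | (S)-2-[5-(1,3-dithian-2-yl)-6-(1-ethoxyethoxy)-2,3-dihydrobenzofuran-2-yl]propan-2-ol | C1CSC(SC1)c1cc2c(cc1OC(C)OCC)O[C@H](C(C)(C)O)C2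
F2 | step 6 | (S)-1-(2,2-dimethylchroman-6-yl)-2-{2-[(S)-6-(1-ethoxyethoxy)-2-(2-hydroxypropan-2-yl)-2,3-dihydrobenzofuran-5-yl]-1,3-dithian-2-yl}ethan-1-ol | CC1(C)CCc2cc([C@@H](O)CC5(SCCCS5)c3cc4c(cc3OC(C)OCC)O[C@H](C(C)(C)O)C4)ccc2O1
F3 | step 3 | 2,4-dihydroxy-5-(3-methylbut-2-en-1-yl)benzaldehyde | CC(C)=CCc1cc(C=O)c(O)cc1O
F4 | step 3 | 4-formyl-6-(3-methylbut-2-en-1-yl)-1,3-phenylene diacetate | CC(C)=CCc1cc(C=O)c(OC(C)=O)cc1OC(C)=O
F5 | step 3 | (R)-4-[(3,3-dimethyloxiran-2-yl)methyl]-6-formyl-1,3-phenylene diacetate | CC1(C)O[C@@H]1Cc1cc(C=O)c(OC(C)=O)cc1OC(C)=O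
F6 | step 1 | 2,2-dimethylchromane | CC1(C)CCc2ccccc2O1
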